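The route rests on disconnecting, in one stroke, the aryl ester C–O bond between the benzoyl carbon of ring A (the methoxy-bearing benzoyl ring) and O4 of the olivetolate ring B, together with the C1–C6 bond of ring A. Ring A carries oxygens at C2 and C4 and a carbon arm at C6, the 1,3-dioxygen pattern of a folded tetraketide whose end carbonyl is the depside carbonyl. Heating a diketo-dioxinone that bears the 2-oxoheptyl terminus as a dioxolane with benzyl olivetolate gives an acylketene; the free 4-hydroxyl of ring B captures it, and aldol closure with dehydration then forms ring A. Selective O-methylation, ketal hydrolysis and hydrogenolysis complete the synthesis.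

Key step: step 7

Remark on the chemistry: the poly-β-carbonyl compounds 3, 7, 12 and 13 are drawn as keto tautomers although they should exist largely as enols, and 13 should form as a stereoisomer mixture that converges on aromatization. Chain atoms in steps 4 and 7 are numbered C1 (ester carbon) to C9 (ketal carbon).

Step 1
Reactants: 1 2,2,6-trimethyl-4H-1,3-dioxin-4-one; 2 acetyl chloride
Product: 3 2,2-dimethyl-6-(2-oxopropyl)-4H-1,3-dioxin-4-one
Conditions: 1 (2 equiv), LiN(SiMe3)2 (2 equiv), THF, −78 °C; then 2 (1 equiv), −78 to −20 °C; sat. aq. NH4Cl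
Reagents that add atoms: none
Why: The lithium dienolate of 1 reacts at its γ-carbon (the 6-methyl group) with the acid chloride in a vinylogous Claisen-type C-acylation, the second equivalent of enolate taking up the proton of the more acidic β-keto product so that it is not acylated twice.

Step 2
Reactants: 4 ethyl 3-oxooctanoate
Product: 5 ethyl 2-(2-pentyl-1,3-dioxolan-2-yl)acetate
Conditions: HOCH2CH2OH (3 equiv), p-TsOH·H2O (cat.), PhMe, reflux, Dean–Stark
Reagents that add atoms: ethylene glycol, OCCO
Why: Acid-catalysed ketalization with azeotropic removal of water masks the ketone of the β-keto ester as a dioxolane and leaves the ester untouched.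

Step 3
Reactants: 5 ethyl 2-(2-pentyl-1,3-dioxolan-2-yl)acetate
Product: 6 N-methoxy-N-methyl-2-(2-pentyl-1,3-dioxolan-2-yl)acetamide
Conditions: MeNH(OMe)·HCl (1.5 equiv), i-PrMgCl (3 equiv), THF, −20 to 0 °C
Reagents that add atoms: N,O-dimethylhydroxylamine hydrochloride, CNOC.Cl
Why: The chloromagnesium amide formed in the flask adds to the ester and the chelated tetrahedral adduct collapses to the Weinreb amide (ester aminolysis by a magnesium amide) under basic conditions that a ketal tolerates.

Step 4
Reactants: 3 2,2-dimethyl-6-(2-oxopropyl)-4H-1,3-dioxin-4-one; 6 N-methoxy-N-methyl-2-(2-pentyl-1,3-dioxolan-2-yl)acetamide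
Product: 7 2,2-dimethyl-6-[2,4-dioxo-5-(2-pentyl-1,3-dioxolan-2-yl)pentyl]-4H-1,3-dioxin-4-one
Conditions: 3 (2.5 equiv), LiN(i-Pr)2 (5 equiv), THF, −78 °C; then 6 (1 equiv), −78 to −40 °C; AcOH quench at −78 °C, pH 7 buffer
Reagents that add atoms: none
Why: Double deprotonation of 3 gives a dianion whose more reactive terminal (methyl-derived) carbon attacks the Weinreb amide in a crossed Claisen condensation, the chelated adduct preventing over-addition and releasing the 1,3-diketone only on the weakly acidic quench that spares the ketal.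

Step 5
Reactants: 8 olivetol (5-pentylbenzene-1,3-diol)
Product: 9 olivetolic acid (2,4-dihydroxy-6-pentylbenzoic acid)
Conditions: MeOMgOCO2Me (2 M in DMF, 5 equiv), 120 °C, N2 sweep; then cold 1 M HCl
Reagents that add atoms: methoxymagnesium methyl carbonate, C[O-].COC([O-])=O.[Mg+2]
Why: Magnesium-phenoxide-directed ortho-carboxylation (a Kolbe–Schmitt-type reaction with the Stiles reagent) delivers CO2 next to a hydroxyl, and the product is held as a magnesium salicylate chelate until the cold acidic work-up.

Step 6
Reactants: 9 olivetolic acid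
Product: 10 benzyl olivetolate (benzyl 2,4-dihydroxy-6-pentylbenzoate)
Conditions: BnBr (1.05 equiv), KHCO3 (1.2 equiv), DMF, rt
Reagents that add atoms: benzyl bromide, BrCc1ccccc1
Why: Hydrogencarbonate ionizes only the carboxylic acid, so SN2 O-alkylation of the carboxylate gives the benzyl ester and leaves both phenols free.

Step 7
Reactants: 7 2,2-dimethyl-6-[2,4-dioxo-5-(2-pentyl-1,3-dioxolan-2-yl)pentyl]-4H-1,3-dioxin-4-one; 10 benzyl olivetolate
Product: 14 benzyl 4-({2,4-dihydroxy-6-[(2-pentyl-1,3-dioxolan-2-yl)methyl]benzoyl}oxy)-2-hydroxy-6-pentylbenzoate, via triketo acylketene 11 (not isolated), via aryl triketo ester 12 (not isolated), via aldol carbinol 13 (not isolated)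
Conditions: 10 (1.5 equiv), PhMe (0.1 M), 110 °C, 2 h; cool to rt, Et3N (3 equiv), CH2Cl2, 12 h; then AcOH (10 equiv), 4 Å MS, rt to 40 °C
Reagents that add atoms: none
Why: Heating 7 expels acetone by a retro-hetero-Diels–Alder reaction to give acylketene 11, which is captured by the free 4-hydroxyl of 10 to form the aryl ester C–O bond of 12 under neutral conditions. Triethylamine then enolizes the C2 methylene of 12 (between the ester and the C3 ketone), which adds to the C7 ketone in a 6-(enolendo)-exo-trig aldol closure to carbinol 13, and acetic acid promotes loss of water and enolization of the C3 and C5 carbonyls, so that ring A is closed by the new chain C2–C7 bond (the C1–C6 bond of ring A). The closest known reaction type is the thermolysis of diketo-dioxinones with alcohols followed by base-then-acid aromatization to resorcylate esters, combined with the familiar acetoacetylation of phenols by dioxinone-derived acylketenes. No stereocentre has to be controlled, since the two centres of 13 vanish on aromatization. The step needs acylation at O4 and not O2 of 10, which the hydrogen bond from the 2-hydroxyl to the benzyl ester carbonyl secures, and it needs a single folding of the chain, which the dioxolane secures by leaving C7 as the only ketone that can form a six-membered carbocycle with C2. Loss of the chain as a pyranone or by re-ionization of the aryl β-keto ester is held back by an excess of 10 at moderate concentration during capture and by a tertiary amine in an aprotic solvent for the aldol, while acetic acid is too weak to hydrolyse the ketal.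

Step 8
Reactants: 14 benzyl 4-({2,4-dihydroxy-6-[(2-pentyl-1,3-dioxolan-2-yl)methyl]benzoyl}oxy)-2-hydroxy-6-pentylbenzoate
Product: 15 benzyl 2-hydroxy-4-({2-hydroxy-4-methoxy-6-[(2-pentyl-1,3-dioxolan-2-yl)methyl]benzoyl}oxy)-6-pentylbenzoate
Conditions: MeI (1.2 equiv), K2CO3 (1.1 equiv), acetone, rt
Reagents that add atoms: iodomethane, CI
Why: Williamson ether synthesis should occur at the most acidic and only non-chelated phenol (the 4-hydroxyl of ring A, para to the ester carbonyl), because the two ortho-hydroxyls are tied up in hydrogen bonds to ester carbonyls.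

Step 9
Reactants: 15 benzyl 2-hydroxy-4-({2-hydroxy-4-methoxy-6-[(2-pentyl-1,3-dioxolan-2-yl)methyl]benzoyl}oxy)-6-pentylbenzoate
Product: 16 benzyl 2-hydroxy-4-{[2-hydroxy-4-methoxy-6-(2-oxoheptyl)benzoyl]oxy}-6-pentylbenzoate
Conditions: 1 M aq. HCl/THF (1:4), rt
Reagents that add atoms: water, O
Why: Acid-catalysed ketal hydrolysis through the oxocarbenium ion frees the ketone under conditions to which the hindered, hydrogen-bonded aryl ester and the benzyl ester are inert.

Step 10
Reactants: 16 benzyl 2-hydroxy-4-{[2-hydroxy-4-methoxy-6-(2-oxoheptyl)benzoyl]oxy}-6-pentylbenzoate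
Product: 17 2-hydroxy-4-{[2-hydroxy-4-methoxy-6-(2-oxoheptyl)benzoyl]oxy}-6-pentylbenzoic acid (target CNP0358566.0)
Conditions: H2 (1 atm), Pd/C (10 wt% palladium on carbon), EtOAc, rt
Reagents that add atoms: none
Why: Catalytic hydrogenolysis cleaves the benzylic C–O bond of the benzyl ester under neutral conditions that spare the aliphatic ketone, the aryl ester and the aryl methyl ether, so the sensitive keto-depside acid is released in the last operation.

Compound list
1 | 2,2,6-trimethyl-4H-1,3-dioxin-4-one | CC1=CC(=O)OC(C)(C)O1 | starting material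
2 | acetyl chloride | CC(=O)Cl | starting material
3 | 2,2-dimethyl-6-(2-oxopropyl)-4H-1,3-dioxin-4-one | CC(=O)CC1=CC(=O)OC(C)(C)O1 | intermediate
4 | ethyl 3-oxooctanoate | CCCCCC(=O)CC(=O)OCC | starting material
5 | ethyl 2-(2-pentyl-1,3-dioxolan-2-yl)acetate | CCCCCC1(CC(=O)OCC)OCCO1 | intermediate
6 | N-methoxy-N-methyl-2-(2-pentyl-1,3-dioxolan-2-yl)acetamide | CCCCCC1(CC(=O)N(C)OC)OCCO1 | intermediate
7 | 2,2-dimethyl-6-[2,4-dioxo-5-(2-pentyl-1,3-dioxolan-2-yl)pentyl]-4H-1,3-dioxin-4-one | CC1(C)OC(=O)C=C(CC(=O)CC(=O)CC2(CCCCC)OCCO2)O1 | intermediate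
8 | olivetol (5-pentylbenzene-1,3-diol) | CCCCCc1cc(O)cc(O)c1 | starting material
9 | olivetolic acid (2,4-dihydroxy-6-pentylbenzoic acid) | CCCCCc1cc(O)cc(O)c1C(=O)O | intermediate
10 | benzyl olivetolate (benzyl 2,4-dihydroxy-6-pentylbenzoate) | CCCCCc1cc(O)cc(O)c1C(=O)OCc1ccccc1 | intermediate
11 | triketo acylketene, 8-(2-pentyl-1,3-dioxolan-2-yl)oct-1-ene-1,3,5,7-tetrone | CCCCCC1(CC(=O)CC(=O)CC(=O)C=C=O)OCCO1 | intermediate
12 | aryl triketo ester, benzyl 2-hydroxy-6-pentyl-4-{[3,5,7-trioxo-8-(2-pentyl-1,3-dioxolan-2-yl)octanoyl]oxy}benzoate | CCCCCC1(CC(=O)CC(=O)CC(=O)CC(=O)Oc2cc(O)c(C(=O)OCc3ccccc3)c(CCCCC)c2)OCCO1 | intermediate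
13 | aldol carbinol, benzyl 2-hydroxy-4-[({2-hydroxy-4,6-dioxo-2-[(2-pentyl-1,3-dioxolan-2-yl)methyl]cyclohexyl}carbonyl)oxy]-6-pentylbenzoate (stereoisomer mixture) | CCCCCC1(CC2(O)CC(=O)CC(=O)C2C(=O)Oc2cc(O)c(C(=O)OCc3ccccc3)c(CCCCC)c2)OCCO1 | intermediate
14 | benzyl 4-({2,4-dihydroxy-6-[(2-pentyl-1,3-dioxolan-2-yl)methyl]benzoyl}oxy)-2-hydroxy-6-pentylbenzoate | CCCCCC1(Cc2cc(O)cc(O)c2C(=O)Oc2cc(O)c(C(=O)OCc3ccccc3)c(CCCCC)c2)OCCO1 | intermediate
15 | benzyl 2-hydroxy-4-({2-hydroxy-4-methoxy-6-[(2-pentyl-1,3-dioxolan-2-yl)methyl]benzoyl}oxy)-6-pentylbenzoate | CCCCCC1(Cc2cc(OC)cc(O)c2C(=O)Oc2cc(O)c(C(=O)OCc3ccccc3)c(CCCCC)c2)OCCO1 | intermediate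
16 | benzyl 2-hydroxy-4-{[2-hydroxy-4-methoxy-6-(2-oxoheptyl)benzoyl]oxy}-6-pentylbenzoate | CCCCCC(=O)Cc1cc(OC)cc(O)c1C(=O)Oc1cc(O)c(C(=O)OCc2ccccc2)c(CCCCC)c1 | intermediate
17 | 2-hydroxy-4-{[2-hydroxy-4-methoxy-6-(2-oxoheptyl)benzoyl]oxy}-6-pentylbenzoic acid | CCCCCC(=O)Cc1cc(OC)cc(O)c1C(=O)Oc1cc(O)c(C(=O)O)c(CCCCC)c1 | target

Total step count: 10 steps, in three converging branches (steps 1–4 to 7, steps 5–6 to 10, then steps 7–10).
Longest linear sequence: 7 steps (steps 2, 3, 4, 7, 8, 9, 10, from 4 to 17).

Steps most likely to fail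

Step 7. The ketene may be consumed by internal O-acylation of a chain enol (pyranone formation) before the moderately nucleophilic phenol captures it. The aryl β-keto ester may also re-ionize under base, or dehydration may stall or cost the ketal. The fallback sets out from 7 and comes back at 15. It builds ring A first as an alkyl ester and forms the depside bond afterwards by classical esterification. Thermolysis of 7 with allyl alcohol (PhMe, 110 °C), then Et3N and AcOH, should give allyl 2,4-dihydroxy-6-[(2-pentyl-1,3-dioxolan-2-yl)methyl]benzoate F1. Methylation of its non-chelated 4-hydroxyl (MeI, K2CO3, acetone) should give allyl 2-hydroxy-4-methoxy-6-[(2-pentyl-1,3-dioxolan-2-yl)methyl]benzoate F2. Deallylation with Pd(PPh3)4 (zerovalent palladium) and morpholine in THF should give 2-hydroxy-4-methoxy-6-[(2-pentyl-1,3-dioxolan-2-yl)methyl]benzoic acid F3. Carbodiimide coupling of F3 with the 4-hydroxyl of 10 (DCC, PhMe, rt) should then give 15, from which steps 9 and 10 follow unchanged.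

Step 4. The dianion may act as a base toward the α-methylene of the Weinreb amide, with β-elimination opening the dioxolane, or addition to the amide may be too slow, so the chain is not extended. The fallback sets out from 6 and comes back at 7. It replaces the acyl transfer by an aldol addition and an oxidation. Reduction of 6 with i-Bu2AlH (THF, −78 °C) should give 2-(2-pentyl-1,3-dioxolan-2-yl)acetaldehyde F4. Addition of the dianion of 3 (LiN(i-Pr)2, THF, −78 °C) to this far more electrophilic aldehyde should give racemic 6-[4-hydroxy-2-oxo-5-(2-pentyl-1,3-dioxolan-2-yl)pentyl]-2,2-dimethyl-4H-1,3-dioxin-4-one F5. Oxidation with Dess–Martin periodinane (NaHCO3, CH2Cl2) should deliver 7.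

Step 5. Carboxylation may take place between the two hydroxyls instead of next to the pentyl chain, may stay incomplete, or may be reversed by loss of CO2 during work-up. The fallback sets out from 3 and comes back at 10, bypassing 8 and 9. It builds the olivetolate ring from an open chain so that the position of the carboxyl is fixed by construction. Claisen acylation of the dianion of 3 with commercial N-methoxy-N-methylhexanamide (LiN(i-Pr)2, THF, −78 °C) should give 2,2-dimethyl-6-(2,4-dioxononyl)-4H-1,3-dioxin-4-one F6. Thermolysis of F6 with benzyl alcohol (PhMe, 110 °C), then K2CO3 in i-PrOH/CH2Cl2 and acidification with HCl, should give 10 directly by acylketene capture and aldol aromatization.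

Further compounds
F1 | step 7 | allyl 2,4-dihydroxy-6-[(2-pentyl-1,3-dioxolan-2-yl)methyl]benzoate | CCCCCC1(Cc2cc(O)cc(O)c2C(=O)OCC=C)OCCO1
F2 | step 7 | allyl 2-hydroxy-4-methoxy-6-[(2-pentyl-1,3-dioxolan-2-yl)methyl]benzoate | CCCCCC1(Cc2cc(OC)cc(O)c2C(=O)OCC=C)OCCO1
F3 | step 7 | 2-hydroxy-4-methoxy-6-[(2-pentyl-1,3-dioxolan-2-yl)methyl]benzoic acid | CCCCCC1(Cc2cc(OC)cc(O)c2C(=O)O)OCCO1
F4 | step 4 | 2-(2-pentyl-1,3-dioxolan-2-yl)acetaldehyde | CCCCCC1(CC=O)OCCO1
F5 | step 4 | 6-[4-hydroxy-2-oxo-5-(2-pentyl-1,3-dioxolan-2-yl)pentyl]-2,2-dimethyl-4H-1,3-dioxin-4-one (racemic) | CC1(C)OC(=O)C=C(CC(=O)CC(O)CC2(CCCCC)OCCO2)O1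
F6 | step 5 | 2,2-dimethyl-6-(2,4-dioxononyl)-4H-1,3-dioxin-4-one | CCCCCC(=O)CC(=O)CC1=CC(=O)OC(C)(C)O1
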